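**Route overview**

- Cuts: the two ester C–O bonds (angelate at C10, 4-methoxybenzoate at C6), then the seven-membered ring at C1–C10 and C6–C7. This leaves a ten-carbon cyclopentenyl(benzyloxy)carbene complex (CO)5Cr=C(OBn)R and the five-carbon dienol silyl ether of prenal. The cyclopentene is the ozonolysis/aldol ring-contraction product of (S)-terpinen-4-ol.
- Enabling feature: with the C6 oxygen read as an enol, the seven-membered ring (C1, C5, C6, C7, C8, C9, C10) is a cyclohepta-1,4-diene. Double bonds C5=C6 and C8=C9 flank the single CH2 carbon C7 and face the C1–C10 single bond, the pattern that a 1,2-dialkenylcyclopropane (ring C6–C7–C8) gives on [3,3] rearrangement.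
- Forward order: cyclopentene first (steps 2 and 3), then the seven-membered ring in one operation by carbene cyclopropanation of the diene and Cope ring enlargement (step 10), then adjustment of C5 and C6 and the two acylations.
- Stereochemistry: C4 is bought with terpinen-4-ol. C1 and C10 arise together in the boat transition state of the rearrangement (E-dienol ether, face chosen by the C4 hydroxyl). C5 is set by epimerisation of the C6 ketone to the trans ring fusion, C6 by hydroxyl-directed hydride delivery, and the Z geometry of the angelate is bought.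

Key step: step 10

Numbering: daucane numbering is used for the bicyclic compounds and, by anticipation, for the carbons of their precursors. C1 is the quaternary ring-fusion carbon (methyl), C2 and C3 the cyclopentane CH2 groups, C4 the carbinol carbon (isopropyl), C5 the ring-fusion CH, C6 the anisoate carbon, C7 the ring CH2, C8 the methyl-bearing alkene carbon, C9 the alkene CH and C10 the angelate carbon. In these terms the target is (1S,4R,5S,6S,10R).

Assumption: (S)-(+)-terpinen-4-ol is taken as available in high enantiomeric purity; the configuration at C4 of every later compound rests on it.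

**Route**

Step 1
Reactants: 1 (S)-(+)-terpinen-4-ol, (1S)-4-methyl-1-(propan-2-yl)cyclohex-3-en-1-ol
Product: 2 (S)-terpinen-4-yl trimethylsilyl ether, trimethyl{[(1S)-4-methyl-1-(propan-2-yl)cyclohex-3-en-1-yl]oxy}silane
Conditions: N-(trimethylsilyl)imidazole, CH2Cl2, rt
Reagents that add atoms: N-(trimethylsilyl)imidazole, C[Si](C)(C)n1ccnc1
Why: Silylation of a hindered tertiary alcohol with a strong neutral trimethylsilyl donor masks the C4 oxygen, so that in step 3 the only free hydroxyl is the one that has to leave and steps 5 to 7 meet no acidic proton.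

Step 2
Reactants: 2 (S)-terpinen-4-yl trimethylsilyl ether
Product: 3 (3S)-6-oxo-3-(propan-2-yl)-3-(trimethylsilyloxy)heptanal
Conditions: O3, CH2Cl2, −78 °C; then Me2S, −78 °C to rt; used crude
Reagents that add atoms: ozone, [O-][O+]=O
Why: Ozonolysis of the trisubstituted ring alkene with reductive work-up opens the cyclohexene to the keto aldehyde without touching the silyl ether or the stereocentre.

Step 3
Reactants: 3 (3S)-6-oxo-3-(propan-2-yl)-3-(trimethylsilyloxy)heptanal
Product: 5 (5R)-2-methyl-5-(propan-2-yl)-5-(trimethylsilyloxy)cyclopent-1-ene-1-carbaldehyde, via aldol adduct 4 (not isolated)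
Conditions: piperidine (0.2 equiv), AcOH (0.2 equiv), toluene, 4 Å molecular sieves, rt to 40 °C
Reagents that add atoms: none
Why: In this amine-salt-catalysed intramolecular aldol condensation the piperidine enamine of the aldehyde adds to the methyl ketone in a 5-exo closure and the new tertiary hydroxyl, the only free one, is lost to give the tetrasubstituted enal, while the silylated C4 oxygen is a poor leaving group under these weakly acidic conditions and the product, having no α-hydrogen, cannot eliminate afterwards.

Step 4
Reactants: 5 (5R)-2-methyl-5-(propan-2-yl)-5-(trimethylsilyloxy)cyclopent-1-ene-1-carbaldehyde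
Product: 6 (5R)-2-methyl-5-(propan-2-yl)-5-(trimethylsilyloxy)cyclopent-1-ene-1-carboxylic acid
Conditions: NaClO2, NaH2PO4, 2-methylbut-2-ene, t-BuOH/H2O, 0 °C, short reaction time
Reagents that add atoms: sodium chlorite (NaClO2), [Na+].[O-]Cl=O
Why: Pinnick oxidation converts the hindered enal into the acid under buffered conditions that should leave the alkene, the stereocentre and, over a short reaction time, the tertiary silyl ether intact.

Step 5
Reactants: 6 (5R)-2-methyl-5-(propan-2-yl)-5-(trimethylsilyloxy)cyclopent-1-ene-1-carboxylic acid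
Product: 7 (5R)-2-methyl-5-(propan-2-yl)-5-(trimethylsilyloxy)cyclopent-1-ene-1-carbonyl chloride
Conditions: 1-chloro-N,N,2-trimethylprop-1-en-1-amine, CH2Cl2, 0 °C to rt; solvent exchanged for THF, used at once
Reagents that add atoms: 1-chloro-N,N,2-trimethylprop-1-en-1-amine, CC(C)=C(Cl)N(C)C
Why: The α-chloroenamine turns carboxylic acids into acid chlorides under neutral conditions in which no HCl is set free, as the acid-labile tertiary silyl ether requires.

Step 6
Reactants: 7 (5R)-2-methyl-5-(propan-2-yl)-5-(trimethylsilyloxy)cyclopent-1-ene-1-carbonyl chloride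
Product: 9 tetramethylammonium pentacarbonyl{[(5R)-2-methyl-5-(propan-2-yl)-5-(trimethylsilyloxy)cyclopent-1-en-1-yl]carbonyl}chromate, via sodium acylchromate 8 (not isolated)
Conditions: Cr(CO)6, NaC10H8 (sodium naphthalenide, 2 equiv), THF, −78 °C; then 7, −78 to 0 °C; then Me4NBr, H2O
Reagents that add atoms: chromium hexacarbonyl Cr(CO)6, O=C=[Cr](=C=O)(=C=O)(=C=O)(=C=O)=C=O; tetramethylammonium bromide, C[N+](C)(C)C.[Br-]
Why: Acylation of the nucleophilic pentacarbonylchromate dianion at the metal by an acid chloride is the established entry to acylchromates when the matching organolithium is not at hand, the fully substituted β-carbon shields the enoyl chloride from conjugate attack, and cation exchange gives the storable tetramethylammonium salt.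

Step 7
Reactants: 9 tetramethylammonium acylchromate
Product: 11 pentacarbonyl{(benzyloxy)[(5R)-2-methyl-5-(propan-2-yl)-5-(trimethylsilyloxy)cyclopent-1-en-1-yl]methylidene}chromium, via acetoxycarbene complex 10 (not isolated)
Conditions: CH3COBr, CH2Cl2, −40 °C; then PhCH2OH, −40 to 0 °C
Reagents that add atoms: benzyl alcohol, OCc1ccccc1
Why: O-Acylation of the acylchromate gives an acyloxycarbene complex whose acetate is displaced at the carbene carbon by an alcohol (addition–elimination), the standard way to alkoxycarbene complexes other than methoxy or ethoxy, and benzyl is chosen because the enol ether it ends up in can later be opened reductively, whereas the aqueous acid needed for a methyl enol ether would ionise the tertiary allylic C4 oxygen next to it (loss of water to the C4=C5 enone, as in a Stork–Danheiser transposition).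

Step 8
Reactants: 11 benzyloxycarbene complex with C4 trimethylsilyl ether
Product: 12 pentacarbonyl{(benzyloxy)[(5R)-5-hydroxy-2-methyl-5-(propan-2-yl)cyclopent-1-en-1-yl]methylidene}chromium
Conditions: 0.1 M aqueous HCl, THF, 0 °C
Reagents that add atoms: none
Why: Brief dilute acid cleaves the tertiary trimethylsilyl ether, which alkoxycarbene complexes of zerovalent chromium tolerate, and the hydroxyl is set free here because it is the control element of step 10.

Step 9
Reactants: 13 prenal (3-methylbut-2-enal)
Product: 14 (E)-1-(tert-butyldimethylsilyloxy)-3-methylbuta-1,3-diene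
Conditions: TBSOTf, Et3N, Et2O, 0 °C to rt; fractional distillation
Reagents that add atoms: tert-butyldimethylsilyl trifluoromethanesulfonate, CC(C)(C)[Si](C)(C)OS(=O)(=O)C(F)(F)F
Why: γ-Deprotonative O-silylation (soft enolisation) of an enal with a silyl triflate and a tertiary amine gives the 1-silyloxy-1,3-diene, of which the required E isomer is expected to predominate and is purified by distillation.

Step 10
Reactants: 12 benzyloxycarbene complex with free C4 hydroxyl; 14 (E)-1-(tert-butyldimethylsilyloxy)-3-methylbuta-1,3-diene
Product: 16 (1S,4R,10R)-6-(benzyloxy)-10-(tert-butyldimethylsilyloxy)dauca-5,8-dien-4-ol, via cis-divinylcyclopropane 15 (not isolated)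
Conditions: 14 (4 equiv), toluene (degassed), 90–110 °C, sealed tube
Reagents that add atoms: none
Why: Proposed new method: loss of one CO on heating frees a coordination site, the electron-poor carbene carbon C6 is attacked by the terminal CH2 carbon C7 of 14 (the δ-position, made nucleophilic through the diene by the silyloxy group) and the chromacyclobutane collapses to the cyclopropane C6–C7–C8 (3-exo closure on the double bond remote from oxygen), giving the 1-benzyloxy-1-alkenyl-2-vinylcyclopropane 15, whose [3,3] shift through a boat transition state breaks C6–C8 and joins C1 to C10, so that the three-membered ring is enlarged to the seven-membered ring carrying the C5=C6 enol ether and the C8=C9 alkene. The nearest precedent is the formal [4+3] annulation of (CO)5M=C(OR)(alkenyl) complexes of chromium and molybdenum with 1,3-dienes, which runs through cyclopropanation of the diene and Cope rearrangement of the cis-divinylcyclopropane; not yet shown are a fully substituted carbene β-carbon (it becomes the quaternary centre C1), a 1-silyloxydiene as partner and a free tertiary hydroxyl on the carbene. C1 and C10 are created together and their relative configuration is fixed by the boat, in which the methyl group on C1 and the hydrogen on C10 are the inward (Z) substituents, so the silyloxy group of the E-dienol ether comes out cis to C2 and trans to the C1 methyl. The absolute sense (which face of the cyclopentene bonds) is controlled by C4: in 15 and in the boat the free hydroxyl can hydrogen-bond to the benzyloxy oxygen on C6, which places the hydroxyl on the outer face and the isopropyl group on the face of the forming C1–C10 bond, so C10 adds anti to the C4 oxygen. The step needs cyclopropanation in preference to Diels–Alder and Michael addition at the alkenyl group, which the fully substituted C1 secures, and reaction at the CH2=C(Me) bond in preference to the enol ether bond, which follows from attack at the unhindered terminus; the inward methyl slows the rearrangement, hence the temperature, at which the donor-substituted cyclopropane stereoisomers (any trans isomer included) should equilibrate by reversible C6–C8 cleavage and leave through the favoured boat.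

Step 11
Reactants: 16 (1S,4R,10R)-6-(benzyloxy)-10-(tert-butyldimethylsilyloxy)dauca-5,8-dien-4-ol
Product: 18 (1S,4R,5S,10R)-10-(tert-butyldimethylsilyloxy)-4-hydroxydauc-8-en-6-one (cis-fused: H5 cis to the C1 methyl), via dilithium alkoxide enolate 17 (not isolated)
Conditions: n-BuLi (1 equiv), THF, −78 °C; lithium 4,4′-di-tert-butylbiphenylide (2.2 equiv), −78 °C; then AcOH in THF, −78 °C
Reagents that add atoms: none
Why: Two-electron reductive cleavage of the benzyl–oxygen bond by a lithium arene radical anion releases the regiodefined enolate without acid, so the tertiary allylic oxygen (as its alkoxide) and the allylic silyl ether are not ionised and the isolated C8=C9 alkene is not reduced, and protonation of C5 at low temperature is expected to occur mainly on the less hindered face, anti to the isopropyl group and the seven-membered ring, which gives the cis-fused ketone.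

Step 12
Reactants: 18 cis-fused hydroxy ketone
Product: 19 (1S,4R,5R,10R)-10-(tert-butyldimethylsilyloxy)-4-hydroxydauc-8-en-6-one (trans-fused: H5 trans to the C1 methyl)
Conditions: DBU (0.2 equiv), toluene, 0 °C to rt, followed until the epimer ratio no longer changes
Reagents that add atoms: none
Why: Base-catalysed epimerisation of a ring-fusion α-stereocentre through the enolate should favour the trans-fused ketone, which moves C6 away from the isopropyl group and places it cis to the small hydroxyl that hydrogen-bonds to the C6 carbonyl, and a catalytic amidine base in an aprotic solvent is chosen to keep retro-aldol cleavage and β-elimination of the β-hydroxy ketone to a minimum.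

Step 13
Reactants: 19 trans-fused hydroxy ketone
Product: 20 (1S,4R,5S,6S,10R)-10-(tert-butyldimethylsilyloxy)dauc-8-ene-4,6-diol
Conditions: Me4NBH(OAc)3, MeCN/AcOH, −30 to 0 °C
Reagents that add atoms: none
Why: In this Saksena–Evans reduction the C4 hydroxyl exchanges an acetate on boron and the alkoxyborohydride delivers hydride intramolecularly to the face of the C6 carbonyl on which the C4 oxygen lies, which gives the 6S alcohol (hydroxyl cis to H5), whereas a reagent approaching from the more open face would be expected to give the C6 epimer.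

Step 14
Reactants: 20 (1S,4R,5S,6S,10R)-10-(tert-butyldimethylsilyloxy)dauc-8-ene-4,6-diol; 21 4-methoxybenzoyl chloride
Product: 22 (1S,4R,5S,6S,10R)-10-(tert-butyldimethylsilyloxy)-4-hydroxydauc-8-en-6-yl 4-methoxybenzoate
Conditions: DMAP (0.2 equiv), pyridine, CH2Cl2, 0 °C to rt
Reagents that add atoms: none
Why: Acylation of the only free secondary hydroxyl with an aroyl chloride under nucleophilic catalysis leaves the tertiary C4 hydroxyl untouched, and C10 is still silylated.

Step 15
Reactants: 22 C6 anisoate with C10 silyl ether
Product: 23 (1S,4R,5S,6S,10R)-4,10-dihydroxydauc-8-en-6-yl 4-methoxybenzoate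
Conditions: HF·pyridine, pyridine, THF, 0 °C to rt
Reagents that add atoms: none
Why: Buffered HF·pyridine cleaves the secondary silyl ether without cleaving or migrating the aryl ester and without ionising the allylic position.

Step 16
Reactants: 23 (1S,4R,5S,6S,10R)-4,10-dihydroxydauc-8-en-6-yl 4-methoxybenzoate; 24 angelic acid, (Z)-2-methylbut-2-enoic acid
Product: 26 (1S,4R,5S,6S,10R)-4-hydroxy-6-(4-methoxybenzoyloxy)dauc-8-en-10-yl (Z)-2-methylbut-2-enoate (CNP0168729.1), via mixed anhydride 25 (not isolated)
Conditions: 24, 2,4,6-trichlorobenzoyl chloride, Et3N, toluene, rt; then 23, 80 °C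
Reagents that add atoms: none
Why: Yamaguchi esterification through the mixed anhydride without a nucleophilic catalyst is the usual way to transfer angelic acid to hindered alcohols with the least Z to E isomerisation, and only the secondary allylic C10 hydroxyl reacts while the tertiary C4 hydroxyl stays free.

**Compound list**

1 | (S)-(+)-terpinen-4-ol | CC1=CC[C@](O)(C(C)C)CC1 | starting material
2 | (S)-terpinen-4-yl trimethylsilyl ether | CC1=CC[C@](O[Si](C)(C)C)(C(C)C)CC1 | intermediate
3 | (3S)-6-oxo-3-(propan-2-yl)-3-(trimethylsilyloxy)heptanal | CC(=O)CC[C@](O[Si](C)(C)C)(CC=O)C(C)C | intermediate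
4 | aldol adduct, (5R)-2-hydroxy-2-methyl-5-(propan-2-yl)-5-(trimethylsilyloxy)cyclopentane-1-carbaldehyde (new centres undefined) | O=CC1C(C)(O)CC[C@@]1(O[Si](C)(C)C)C(C)C | intermediate (not isolated)
5 | (5R)-2-methyl-5-(propan-2-yl)-5-(trimethylsilyloxy)cyclopent-1-ene-1-carbaldehyde | O=CC1=C(C)CC[C@@]1(O[Si](C)(C)C)C(C)C | intermediate
6 | (5R)-2-methyl-5-(propan-2-yl)-5-(trimethylsilyloxy)cyclopent-1-ene-1-carboxylic acid | OC(=O)C1=C(C)CC[C@@]1(O[Si](C)(C)C)C(C)C | intermediate
7 | (5R)-2-methyl-5-(propan-2-yl)-5-(trimethylsilyloxy)cyclopent-1-ene-1-carbonyl chloride | ClC(=O)C1=C(C)CC[C@@]1(O[Si](C)(C)C)C(C)C | intermediate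
8 | sodium pentacarbonyl(acyl)chromate of 7 | [Na+].[O-]C(C1=C(C)CC[C@@]1(O[Si](C)(C)C)C(C)C)=[Cr](=C=O)(=C=O)(=C=O)(=C=O)=C=O | intermediate (not isolated)
9 | tetramethylammonium pentacarbonyl(acyl)chromate | C[N+](C)(C)C.[O-]C(C1=C(C)CC[C@@]1(O[Si](C)(C)C)C(C)C)=[Cr](=C=O)(=C=O)(=C=O)(=C=O)=C=O | intermediate
10 | pentacarbonyl[acetoxy(cyclopentenyl)carbene]chromium, C4 trimethylsilyl ether | CC(=O)OC(C1=C(C)CC[C@@]1(O[Si](C)(C)C)C(C)C)=[Cr](=C=O)(=C=O)(=C=O)(=C=O)=C=O | intermediate (not isolated)
11 | pentacarbonyl{(benzyloxy)[(5R)-2-methyl-5-(propan-2-yl)-5-(trimethylsilyloxy)cyclopent-1-en-1-yl]methylidene}chromium | C(c1ccccc1)OC(C1=C(C)CC[C@@]1(O[Si](C)(C)C)C(C)C)=[Cr](=C=O)(=C=O)(=C=O)(=C=O)=C=O | intermediate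
12 | pentacarbonyl{(benzyloxy)[(5R)-5-hydroxy-2-methyl-5-(propan-2-yl)cyclopent-1-en-1-yl]methylidene}chromium | C(c1ccccc1)OC(C1=C(C)CC[C@@]1(O)C(C)C)=[Cr](=C=O)(=C=O)(=C=O)(=C=O)=C=O | intermediate
13 | prenal (3-methylbut-2-enal) | CC(C)=CC=O | starting material
14 | (E)-1-(tert-butyldimethylsilyloxy)-3-methylbuta-1,3-diene | CC(=C)/C=C/O[Si](C)(C)C(C)(C)C | intermediate
15 | 1-benzyloxy-1-[(5R)-5-hydroxy-2-methyl-5-(propan-2-yl)cyclopent-1-en-1-yl]-2-methyl-2-[(E)-2-(tert-butyldimethylsilyloxy)ethenyl]cyclopropane, alkenyl groups cis | O(Cc1ccccc1)[C@@]2(C3=C(C)CC[C@@]3(O)C(C)C)C[C@]2(C)/C=C/O[Si](C)(C)C(C)(C)C | intermediate (not isolated)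
16 | (1S,4R,10R)-6-(benzyloxy)-10-(tert-butyldimethylsilyloxy)dauca-5,8-dien-4-ol | CC(C)(C)[Si](C)(C)O[C@@H]1C=C(C)CC(OCc3ccccc3)=C2[C@]1(C)CC[C@@]2(O)C(C)C | intermediate
17 | dilithium alkoxide enolate of the C6 ketone | [Li+].[Li+].CC(C)(C)[Si](C)(C)O[C@@H]1C=C(C)CC([O-])=C2[C@]1(C)CC[C@@]2([O-])C(C)C | intermediate (not isolated)
18 | (1S,4R,5S,10R)-10-(tert-butyldimethylsilyloxy)-4-hydroxydauc-8-en-6-one, cis-fused | CC(C)(C)[Si](C)(C)O[C@@H]1C=C(C)CC(=O)[C@H]2[C@]1(C)CC[C@@]2(O)C(C)C | intermediate
19 | (1S,4R,5R,10R)-10-(tert-butyldimethylsilyloxy)-4-hydroxydauc-8-en-6-one, trans-fused | CC(C)(C)[Si](C)(C)O[C@@H]1C=C(C)CC(=O)[C@@H]2[C@]1(C)CC[C@@]2(O)C(C)C | intermediate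
20 | (1S,4R,5S,6S,10R)-10-(tert-butyldimethylsilyloxy)dauc-8-ene-4,6-diol | CC(C)(C)[Si](C)(C)O[C@@H]1C=C(C)C[C@H](O)[C@@H]2[C@]1(C)CC[C@@]2(O)C(C)C | intermediate
21 | 4-methoxybenzoyl chloride | COc1ccc(cc1)C(Cl)=O | starting material
22 | (1S,4R,5S,6S,10R)-10-(tert-butyldimethylsilyloxy)-4-hydroxydauc-8-en-6-yl 4-methoxybenzoate | CC(C)(C)[Si](C)(C)O[C@@H]1C=C(C)C[C@H](OC(=O)c3ccc(OC)cc3)[C@@H]2[C@]1(C)CC[C@@]2(O)C(C)C | intermediate
23 | (1S,4R,5S,6S,10R)-4,10-dihydroxydauc-8-en-6-yl 4-methoxybenzoate | O[C@@H]1C=C(C)C[C@H](OC(=O)c2ccc(OC)cc2)[C@@H]2[C@]1(C)CC[C@@]2(O)C(C)C | intermediate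
24 | angelic acid, (Z)-2-methylbut-2-enoic acid | C/C=C(/C)C(=O)O | starting material
25 | (Z)-2-methylbut-2-enoic 2,4,6-trichlorobenzoic anhydride | C/C=C(/C)C(=O)OC(=O)c1c(Cl)cc(Cl)cc1Cl | intermediate (not isolated)
26 | (1S,4R,5S,6S,10R)-4-hydroxy-6-(4-methoxybenzoyloxy)dauc-8-en-10-yl (Z)-2-methylbut-2-enoate | C/C=C(/C)C(=O)O[C@@H]1C=C(C)C[C@H](OC(=O)c2ccc(OC)cc2)[C@@H]2[C@]1(C)CC[C@@]2(O)C(C)C | target

**Step count and risks**

Total step count: 16. Longest linear sequence: 15 steps (steps 1 to 8 and 10 to 16, from 1 to 26); diene 14 is made in one step (step 9).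

Steps most likely to fail:

1. Step 10 (the step proposed as a new method). The hindered, fully substituted alkenylcarbene may fail to cyclopropanate the diene and be lost to carbene dimerisation or CO-insertion pathways. A trans-cyclopropane may not equilibrate, the rearrangement may be too slow because of the inward methyl group, or the hydrogen bond may not discriminate the two faces of the cyclopentene. Fallback with known chemistry, setting out from acid 6 and returning at ketone 18: the same cyclopropane and the same [3,3] shift would be reached through titanium chemistry. Acid 6 is converted (MeI, K2CO3, DMF) into methyl (5R)-2-methyl-5-(propan-2-yl)-5-(trimethylsilyloxy)cyclopent-1-ene-1-carboxylate F1. F1 undergoes a Kulinkovich hydroxycyclopropanation in its alkene-exchange variant with diene 14 (ClTi(OiPr)3, c-C5H9MgCl, exchange of the titanacyclopropane onto the CH2=C(Me) bond of 14), which should give the cis-1-alkenyl-2-vinylcyclopropanol F2. As its alkoxide F2 should rearrange on warming (oxy-anion-assisted divinylcyclopropane rearrangement, the known route from cis-1,2-dialkenylcyclopropanols to cyclohept-4-enones) to the C5=C6 enolate. Protonation of the enolate gives (1S,4R,5S,10R)-10-(tert-butyldimethylsilyloxy)-4-(trimethylsilyloxy)dauc-8-en-6-one F3, and dilute aqueous HCl in THF removes the trimethylsilyl group to give 18. Steps 5 to 8, 10 and 11 are then not needed.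

2. Step 12. Enolisation at the hindered C5 may be outrun by deprotonation at the more acidic C7. That would move the C8=C9 double bond into conjugation with the ketone and expose the C10 silyloxy group to elimination from the dienolate. Retro-aldol opening of the C4–C5 bond is a further drain. Fallback, setting out from enol ether 16 and returning at ketone 19: the C5 hydrogen would be put in under reagent control instead of by equilibration. The dilithium alkoxide enolate 17, generated as in step 11, is trapped with allyl chloroformate to give diallyl (1S,4R,10R)-10-(tert-butyldimethylsilyloxy)dauca-5,8-diene-4,6-diyl dicarbonate F4. Palladium-catalysed decarboxylative protonation (Pd2(dba)3, a t-Bu-PHOX ligand of the enantiomeric series that directs the proton to the face of C5 anti to the C4 oxygen, HCO2H, dioxane) then frees both oxygens and protonates the enolate under ligand control, giving 19 directly. Steps 11 and 12 are replaced.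

3. Step 16. Acylation of the neopentylic allylic C10 hydroxyl may be too slow, and the angelate may isomerise to the tiglate in the mixed anhydride or in the product. Fallback, setting out from alcohol 23 and returning at target 26: the Z-enoate would be built on the alcohol instead of being transferred. Alcohol 23 is esterified with 2-[bis(2,2,2-trifluoroethoxy)phosphoryl]propanoic acid (DCC, DMAP, CH2Cl2) to (1S,4R,5S,6S,10R)-4-hydroxy-6-(4-methoxybenzoyloxy)dauc-8-en-10-yl 2-[bis(2,2,2-trifluoroethoxy)phosphoryl]propanoate F5. Still–Gennari olefination of F5 with acetaldehyde (KN(SiMe3)2, 18-crown-6, THF, −78 °C) should form the (Z)-2-methylbut-2-enoate under kinetic control, giving 26.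

Further compounds

F1 | step 10 | methyl (5R)-2-methyl-5-(propan-2-yl)-5-(trimethylsilyloxy)cyclopent-1-ene-1-carboxylate | COC(=O)C1=C(C)CC[C@@]1(O[Si](C)(C)C)C(C)C
F2 | step 10 | 1-[(5R)-2-methyl-5-(propan-2-yl)-5-(trimethylsilyloxy)cyclopent-1-en-1-yl]-2-methyl-2-[(E)-2-(tert-butyldimethylsilyloxy)ethenyl]cyclopropan-1-ol, alkenyl groups cis | O[C@@]2(C3=C(C)CC[C@@]3(O[Si](C)(C)C)C(C)C)C[C@]2(C)/C=C/O[Si](C)(C)C(C)(C)C
F3 | step 10 | (1S,4R,5S,10R)-10-(tert-butyldimethylsilyloxy)-4-(trimethylsilyloxy)dauc-8-en-6-one | CC(C)(C)[Si](C)(C)O[C@@H]1C=C(C)CC(=O)[C@H]2[C@]1(C)CC[C@@]2(O[Si](C)(C)C)C(C)C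
F4 | step 12 | diallyl (1S,4R,10R)-10-(tert-butyldimethylsilyloxy)dauca-5,8-diene-4,6-diyl dicarbonate | CC(C)(C)[Si](C)(C)O[C@@H]1C=C(C)CC(OC(=O)OCC=C)=C2[C@]1(C)CC[C@@]2(OC(=O)OCC=C)C(C)C
F5 | step 16 | (1S,4R,5S,6S,10R)-4-hydroxy-6-(4-methoxybenzoyloxy)dauc-8-en-10-yl 2-[bis(2,2,2-trifluoroethoxy)phosphoryl]propanoate | CC(P(=O)(OCC(F)(F)F)OCC(F)(F)F)C(=O)O[C@@H]1C=C(C)C[C@H](OC(=O)c2ccc(OC)cc2)[C@@H]2[C@]1(C)CC[C@@]2(O)C(C)C
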